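**Retrosynthetic overview**
1. Feature: in the γ-butyrolactone ring (O1–C2–C3–C4–C5), C4 carries a CH2 bound to the 3,4-dimethoxyphenyl ring and sits next to the fully substituted carbinol carbon C3. Tying that CH2 back to C3 gives a cyclopropane fused on C3–C4, in which the CH2 is a strained electrophile and C3 a masked enolate.
2. C3–OH is traced back to C3–C(O)CH3 (Baeyer–Villiger, retention). The acetyl group also serves as the second activator of the cyclopropane.
3. Key disconnection: the aryl–CH2 bond (aryl cuprate on the cyclopropane CH2) and the C3–CH2Ar′ bond (benzylic bromide on the released enolate), both made in one flask from (1S,5R)-1-acetyl-3-oxabicyclo[3.1.0]hexan-2-one.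
4. The bicyclic ketone comes from the matching lactone acid (acid chloride, methylzinc). The acid comes from (R)-epichlorohydrin and diethyl malonate, the only external source of chirality.
5. Ring order: the cyclopropane forms first and the lactone closes on it in the same cascade. The cyclopropane is spent in the key step, the lactone stays to the end, and both arenes are bought.

Key step: step 6

Remark (numbering): the lactone is numbered O1, C2 (C=O), C3, C4, C5 and the bicycle C1 (quaternary), C2 (C=O), O3, C4 (OCH2), C5 (CH), C6 (cyclopropane CH2). C1, C5 and C6 of the bicycle become C3, C4 and the veratryl CH2 of the lactone.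
Remark (access to the bicycle): a carbene cyclopropanation of allyl 2-diazoacetoacetate would be shorter. Acceptor/acceptor carbenes on an unsubstituted allyl ester offer no dependable enantiocontrol, so the chiral pool is used instead.

**Step 1**
Reactants: 1 (R)-epichlorohydrin; 2 diethyl malonate
Product: 5 ethyl (1S,5R)-2-oxo-3-oxabicyclo[3.1.0]hexane-1-carboxylate, via epoxymalonate 3 (not isolated), via cyclopropylmethoxide 4 (not isolated)
Conditions: NaOEt (1.1 equiv), EtOH, 0 °C → reflux
Reagents that add atoms: sodium ethoxide, CC[O-].[Na+] (sodium of 4 only; all atoms of 5 come from 1 and 2)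
Why: Malonate alkylation/epoxide transposition/3-exo-tet cyclopropanation/lactonisation cascade: the malonate anion opens the epoxide of 1 at its CH2, the alkoxide displaces chloride to give 3, the re-formed carbanion closes the three-membered ring by SN2 inversion at the stereogenic carbon (sets C5 as R), and the freed alkoxide 4 can lactonise only onto the cis ester, which fixes C1 as S.

**Step 2**
Reactants: 5 ethyl (1S,5R)-2-oxo-3-oxabicyclo[3.1.0]hexane-1-carboxylate
Product: 7 (1S,5R)-2-oxo-3-oxabicyclo[3.1.0]hexane-1-carboxylic acid, via disodium dicarboxylate 6 (not isolated)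
Conditions: NaOH (2.2 equiv), H2O/EtOH, 0 °C → rt; then 2 M HCl to pH 1, rt
Reagents that add atoms: sodium hydroxide, [Na+].[OH-] (carboxyl oxygen of 7; sodium of 6)
Why: Exhaustive saponification followed by acid-induced re-lactonisation: both acyl groups are cleaved to 6, in which C1 is no longer stereogenic, and on acidification only the carboxyl group cis to the CH2OH group can close the five-membered lactone, so C5 (R) restores C1 as S.

**Step 3**
Reactants: 7 (1S,5R)-2-oxo-3-oxabicyclo[3.1.0]hexane-1-carboxylic acid
Product: 9 (1S,5R)-1-acetyl-3-oxabicyclo[3.1.0]hexan-2-one, via acid chloride 8 (not isolated)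
Conditions: (COCl)2 (1.2 equiv), cat. DMF, CH2Cl2, 0 °C → rt, concentrate; MeZnCl (1.2 equiv), Pd(PPh3)4 (3 mol %), THF, 0 °C → rt
Reagents that add atoms: oxalyl chloride, ClC(=O)C(=O)Cl (chlorine of 8); methylzinc chloride, C[Zn]Cl (methyl group of 9)
Why: Acid chloride formation through the chloroiminium species, then Negishi-type acylation: the acylpalladium(II) species from 8 takes up methyl from zinc and reductively eliminates to the ketone, and methylzinc chloride is too unreactive to add to the ketone, the lactone or the strained ring, so both stereocentres pass through unchanged.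

**Step 4**
Reactants: 10 4-bromo-1,2-dimethoxybenzene
Product: 11 (3,4-dimethoxyphenyl)magnesium bromide (titrated THF solution)
Conditions: Mg turnings (1.1 equiv), cat. I2, THF, rt → 45 °C
Reagents that add atoms: magnesium, [Mg]
Why: Grignard formation by insertion of magnesium into the aryl C–Br bond; the methoxy groups are inert and no stereocentre is involved.

**Step 5**
Reactants: 12 [4-(benzyloxy)-3-methoxyphenyl]methanol
Product: 13 4-(benzyloxy)-3-methoxybenzyl bromide
Conditions: PBr3 (0.4 equiv), Et2O, 0 °C; used without storage
Reagents that add atoms: phosphorus tribromide, BrP(Br)Br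
Why: Bromination of a benzylic alcohol through its phosphite ester with SN2 displacement by bromide; the electron-rich bromide is labile and is therefore made just before use.

**Step 6**
Reactants: 9 (1S,5R)-1-acetyl-3-oxabicyclo[3.1.0]hexan-2-one; 11 (3,4-dimethoxyphenyl)magnesium bromide; 13 4-(benzyloxy)-3-methoxybenzyl bromide
Product: 16 (3R,4R)-3-acetyl-3-[4-(benzyloxy)-3-methoxybenzyl]-4-(3,4-dimethoxybenzyl)dihydrofuran-2(3H)-one, via diarylcuprate 14 (not isolated), via magnesium enolate 15 (not isolated)
Conditions: 11 (2.4 equiv), CuBr·SMe2 (1.2 equiv), THF/Me2S, −40 °C; 9 (1.0 equiv), −40 → 0 °C; then DMPU, 13 (2.5 equiv), 0 °C → rt; aq NH4Cl/NH3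
Reagents that add atoms: copper(I) bromide–dimethyl sulfide complex, Br[Cu].CSC (copper of 14 only; all atoms of 16 come from 9, 11 and 13)
Why: The Gilman-type cuprate 14, formed with no free Grignard reagent left, attacks the unsubstituted cyclopropane carbon C6 of 9 from the rear of the C1–C6 bond (SN2-like oxidative addition to copper(III), then reductive elimination), which forms the aryl–CH2 bond and releases the ring strain into the chelated β-keto lactone enolate 15; after DMPU has loosened the magnesium chelate, 15 is C-benzylated by 13, which forms the C3–CH2 bond. The closest known reaction type is the homoconjugate addition of organocuprates to doubly activated cyclopropanes, coupled with alkylation of the stabilised β-dicarbonyl enolate that it delivers. No ring is closed: the three-membered ring opens and the lactone ring stays intact. C5 of 9 is not touched and becomes C4 (R) of 16, while the new quaternary centre C3 (R) is set by substrate control, since allylic strain with the enolate methyl group tilts the C4 arylmethyl group over one face of the planar enolate and 13 enters from the other, leaving the two arylmethyl groups trans and the acetyl group cis to the C4 substituent. The step needs attack at C6 rather than at the ketone or lactone carbonyl, secured by the soft copper reagent at low temperature, and cleavage of C1–C6 rather than C1–C5, secured because C6 is the only unhindered ring carbon and the C1–C6 bond is aligned with the π* orbital of the lactone carbonyl whereas the fusion bond C1–C5 lies close to the lactone plane. C- over O-alkylation is favoured by the soft, very reactive benzylic bromide, and the excess of 13 covers what the residual arylcopper consumes.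

**Step 7**
Reactants: 16 (3R,4R)-3-acetyl-3-[4-(benzyloxy)-3-methoxybenzyl]-4-(3,4-dimethoxybenzyl)dihydrofuran-2(3H)-one
Product: 17 (3S,4S)-3-[4-(benzyloxy)-3-methoxybenzyl]-4-(3,4-dimethoxybenzyl)-2-oxotetrahydrofuran-3-yl acetate
Conditions: mCPBA (3 equiv), TFA (1 equiv), CH2Cl2, 0 °C → rt, dark; aq Na2S2O3/NaHCO3
Reagents that add atoms: 3-chloroperoxybenzoic acid, OOC(=O)c1cccc(Cl)c1
Why: Baeyer–Villiger oxidation: in the Criegee adduct of the methyl ketone the fully substituted C3 migrates in preference to methyl and with retention, so the acetoxy group takes the place of acetyl cis to the C4 substituent (the descriptors change to 3S,4S through CIP priorities only), with acid catalysis offsetting the hindrance and mCPBA rather than a stronger peracid sparing the electron-rich arenes.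

**Step 8**
Reactants: 17 (3S,4S)-3-[4-(benzyloxy)-3-methoxybenzyl]-4-(3,4-dimethoxybenzyl)-2-oxotetrahydrofuran-3-yl acetate
Product: 18 (3S,4S)-3-[4-(benzyloxy)-3-methoxybenzyl]-4-(3,4-dimethoxybenzyl)-3-hydroxydihydrofuran-2(3H)-one
Conditions: K2CO3 (0.2 equiv), MeOH, 0 °C → rt; 1 M HCl work-up
Reagents that add atoms: none
Why: Base-catalysed transesterification (Zemplén-type deacetylation): the acetate α to the lactone carbonyl is an activated ester and passes its acetyl group to methanol, any lactone opened by methoxide re-closes on acidification, and neither the quaternary C3 nor C4 can epimerise.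

**Step 9**
Reactants: 18 (3S,4S)-3-[4-(benzyloxy)-3-methoxybenzyl]-4-(3,4-dimethoxybenzyl)-3-hydroxydihydrofuran-2(3H)-one
Product: 19 trachelogenin, (3S,4S)-4-(3,4-dimethoxybenzyl)-3-hydroxy-3-(4-hydroxy-3-methoxybenzyl)dihydrofuran-2(3H)-one
Conditions: H2 (1 atm), 10 % Pd/C, EtOAc–EtOH, rt
Reagents that add atoms: none
Why: Catalytic hydrogenolysis of the aryl benzyl ether; the lactone, the non-benzylic tertiary alcohol and the aryl methyl ethers are inert, so the phenol is released with the (3S,4S) configuration intact.

**Compound list**
1 | (R)-epichlorohydrin | ClC[C@H]1CO1 | starting material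
2 | diethyl malonate | CCOC(=O)CC(=O)OCC | starting material
3 | diethyl 2-{[(2R)-oxiran-2-yl]methyl}propanedioate | CCOC(=O)C(C[C@@H]1CO1)C(=O)OCC | intermediate
4 | sodium alkoxide of diethyl (2R)-2-(hydroxymethyl)cyclopropane-1,1-dicarboxylate | CCOC(=O)C1(C(=O)OCC)C[C@H]1C[O-].[Na+] | intermediate
5 | ethyl (1S,5R)-2-oxo-3-oxabicyclo[3.1.0]hexane-1-carboxylate | CCOC(=O)[C@]12C[C@H]1COC2=O | intermediate
6 | disodium (2R)-2-(hydroxymethyl)cyclopropane-1,1-dicarboxylate | [Na+].[Na+].[O-]C(=O)C1(C([O-])=O)C[C@H]1CO | intermediate
7 | (1S,5R)-2-oxo-3-oxabicyclo[3.1.0]hexane-1-carboxylic acid | OC(=O)[C@]12C[C@H]1COC2=O | intermediate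
8 | (1R,5R)-2-oxo-3-oxabicyclo[3.1.0]hexane-1-carbonyl chloride (same spatial arrangement as 7) | ClC(=O)[C@]12C[C@H]1COC2=O | intermediate
9 | (1S,5R)-1-acetyl-3-oxabicyclo[3.1.0]hexan-2-one | CC(=O)[C@]12C[C@H]1COC2=O | intermediate
10 | 4-bromo-1,2-dimethoxybenzene | COc1ccc(Br)cc1OC | starting material
11 | (3,4-dimethoxyphenyl)magnesium bromide | COc1ccc([Mg]Br)cc1OC | intermediate
12 | [4-(benzyloxy)-3-methoxyphenyl]methanol | COc1cc(CO)ccc1OCc1ccccc1 | starting material
13 | 4-(benzyloxy)-3-methoxybenzyl bromide | COc1cc(CBr)ccc1OCc1ccccc1 | intermediate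
14 | bromomagnesium bis(3,4-dimethoxyphenyl)cuprate | COc1ccc([Cu-]c2ccc(OC)c(OC)c2)cc1OC.[Mg+]Br | intermediate
15 | chelated bromomagnesium enolate of (4R)-3-acetyl-4-(3,4-dimethoxybenzyl)dihydrofuran-2(3H)-one | C/C(O[Mg]Br)=C1/C(=O)OC[C@@H]1Cc1ccc(OC)c(OC)c1 | intermediate
16 | (3R,4R)-3-acetyl-3-[4-(benzyloxy)-3-methoxybenzyl]-4-(3,4-dimethoxybenzyl)dihydrofuran-2(3H)-one | COc1cc(C[C@@]2(C(C)=O)C(=O)OC[C@@H]2Cc2ccc(OC)c(OC)c2)ccc1OCc1ccccc1 | intermediate
17 | (3S,4S)-3-[4-(benzyloxy)-3-methoxybenzyl]-4-(3,4-dimethoxybenzyl)-2-oxotetrahydrofuran-3-yl acetate | COc1cc(C[C@@]2(OC(C)=O)C(=O)OC[C@@H]2Cc2ccc(OC)c(OC)c2)ccc1OCc1ccccc1 | intermediate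
18 | (3S,4S)-3-[4-(benzyloxy)-3-methoxybenzyl]-4-(3,4-dimethoxybenzyl)-3-hydroxydihydrofuran-2(3H)-one | COc1cc(C[C@@]2(O)C(=O)OC[C@@H]2Cc2ccc(OC)c(OC)c2)ccc1OCc1ccccc1 | intermediate
19 | trachelogenin, (3S,4S) | COc1cc(C[C@@]2(O)C(=O)OC[C@@H]2Cc2ccc(OC)c(OC)c2)ccc1O | target

**Total step count:** 9. **Longest linear sequence:** 7 (steps 1, 2, 3, 6, 7, 8, 9).

**Steps most likely to fail**

Step 6.
- What may go wrong: slow C-alkylation of the tightly chelated magnesium enolate, loss of the benzylic bromide through coupling with the residual arylcopper, and some aryl transfer to the ketone carbonyl.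
- Fallback: the two bond formations are separated and the enolate counter-ion is changed. The fallback sets out from 9. Opening with 14 as in step 6, but with an NH4Cl quench in place of the bromide, should give (4R)-3-acetyl-4-(3,4-dimethoxybenzyl)dihydrofuran-2(3H)-one F1 (C3 epimers and enol, of no consequence). F1 is freed from copper and arene residues by chromatography. Its caesium enolate (Cs2CO3, DMF, 0 °C → rt) is then benzylated with 13 anti to the C4 substituent, and the route is rejoined at 16.

Step 7.
- What may go wrong: sluggish peracid addition to the hindered, electron-poor ketone, competing oxidation of the electron-rich aromatic rings, and competing methyl migration.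
- Fallback: the oxygen is placed at C3 before the benzyl group, so that no acyl migration is needed. The fallback sets out from 5. The ester-activated cyclopropane is opened with 14 (THF, −40 → 0 °C, NH4Cl quench) to ethyl (4R)-4-(3,4-dimethoxybenzyl)-2-oxotetrahydrofuran-3-carboxylate F2. Saponification, acidification and heating in toluene should give (4R)-4-(3,4-dimethoxybenzyl)dihydrofuran-2(3H)-one F3. Enolate hydroxylation (KHMDS, 2-(phenylsulfonyl)-3-phenyloxaziridine, THF, −78 °C) gives (4S)-4-(3,4-dimethoxybenzyl)-3-hydroxydihydrofuran-2(3H)-one F4, whose C3 configuration is irrelevant. Its dianion (LDA, 2.2 equiv, THF–DMPU, −78 → −20 °C) is benzylated at C3 by 13 anti to the C4 substituent. The route is rejoined at 18, bypassing 16 and 17.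

Step 3.
- What may go wrong: opening of the doubly activated cyclopropane by chloride during acid chloride formation, and decarbonylation at palladium before methyl transfer.
- Fallback: the methyl ketone is built by decarboxylative acylation without chloride or an organometallic reagent. The fallback sets out from 7. 1,1′-Carbonyldiimidazole (THF, rt) gives (1S,5R)-1-(1H-imidazole-1-carbonyl)-3-oxabicyclo[3.1.0]hexan-2-one F5. F5 is treated with magnesium bis(mono-tert-butyl malonate) (Masamune–Brooks acylation, THF, rt → 40 °C) to give tert-butyl 3-oxo-3-[(1S,5R)-2-oxo-3-oxabicyclo[3.1.0]hexan-1-yl]propanoate F6. TFA in CH2Cl2, then warming in toluene, removes the tert-butyl group and the carboxyl group, and the route is rejoined at 9.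

**Further compounds**
F1 | step 6 | (4R)-3-acetyl-4-(3,4-dimethoxybenzyl)dihydrofuran-2(3H)-one | CC(=O)C1C(=O)OC[C@@H]1Cc1ccc(OC)c(OC)c1
F2 | step 7 | ethyl (4R)-4-(3,4-dimethoxybenzyl)-2-oxotetrahydrofuran-3-carboxylate | CCOC(=O)C1C(=O)OC[C@@H]1Cc1ccc(OC)c(OC)c1
F3 | step 7 | (4R)-4-(3,4-dimethoxybenzyl)dihydrofuran-2(3H)-one | O=C1C[C@@H](Cc2ccc(OC)c(OC)c2)CO1
F4 | step 7 | (4S)-4-(3,4-dimethoxybenzyl)-3-hydroxydihydrofuran-2(3H)-one | OC1C(=O)OC[C@@H]1Cc1ccc(OC)c(OC)c1
F5 | step 3 | (1S,5R)-1-(1H-imidazole-1-carbonyl)-3-oxabicyclo[3.1.0]hexan-2-one | O=C(n1ccnc1)[C@]12C[C@H]1COC2=O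
F6 | step 3 | tert-butyl 3-oxo-3-[(1S,5R)-2-oxo-3-oxabicyclo[3.1.0]hexan-1-yl]propanoate | CC(C)(C)OC(=O)CC(=O)[C@]12C[C@H]1COC2=O
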